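Readings and results were computed for substances that don't exist, and the scatter is random.

You asked for a quick number, and I start from the late times, since what matters is whether this flask ever gets back to its early peak.

| flask | substrate | partner | remark | time |
|---|---|---|---|---|
| autumn | 20 mM | 14 mM | the very flask that is asked about, followed so far |  |
| dawn | 40 mM | 14 mM | run made earlier |  |
| flask | 20 mM | 14.0 mM |  | 3.0 h |

- autumn (time / min: target / %): 0.667: 9.7; 1.33: 14.4; 3.00: 19.2; 6.00: 17.2; 12.0: 15.9; 25.0: 15.8; 50.0: 17.8
- dawn (time / min: target / %): 0.667: 7.6; 1.50: 12.0; 3.00: 13.0; 8.00: 10.1; 15.0: 10.1; 30.0: 11.8; 80.0: 12.5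

(standard deviation of a reading: 1 percentage point)

* time, not beyond 3.0 h, at which the flask holds most target, in min
* the amount of target, in percent of the substrate charged, at that time
* earliest time at which at least nineteen twentieths of that best amount are there, in min
* latest time at which they still are



In the autumn run, which is this flask followed so far, the readings from 12.0 min on average 16.5%, against 19.2% at 3.00 min. That gives a ratio of 0.859, which I call the keep, the late level of target as a fraction of its early peak. The dawn run, with twice the substrate, reads 0.856.

The threshold asked about, taken on the autumn peak reading, is 18.2%, and the late level lies below it. The last autumn step up is 2 percentage points, but two readings differ by 1.4 points from scatter alone, so I read no climb. I therefore commit to the early peak for this flask, near 3.00 min and about 19.2%, with the window shut before the 17.2% read at 6.00 min.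

Your forecast parts from me here. It expects the flask “highest at the 3 h limit, though only narrowly above the early peak”, and it gives 19.7% at 180 min, with a window from 2.5 min to 3 h.

    substrate → intermediate (k = 0.0150 s⁻¹)
    partner + intermediate → target (k = 0.800 L mol⁻¹ s⁻¹)
    target ⇌ isomer of the product (K = 1.90, k = 0.0120 s⁻¹)
    intermediate → side product A (k = 0.00670 s⁻¹)
    substrate + intermediate → side product B (k = 0.0570 L mol⁻¹ s⁻¹)

The flask peaks at 2.86 min with 18.8%, and its window runs from 2.01 min to 4.58 min. By 0.300 h substrate stands at 0% with 31.5% of partner left, and target stands at 16.5%. Multiplied into the best, the keep gives 16.1% for the end of this flask, which holds 16.5%. Multiplied into the 36.7% of the neighbour charged with 56 mM of partner, it gives 31.5%, and that neighbour ends at 28.8%.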